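## The problem

CNP0228612.0 (35, C30H22O17) is a linear chain of five benzene rings A–E joined by four diaryl ether bonds and carrying thirteen free hydroxyl groups; it has no stereogenic centre, axis or double bond, so every question is one of position. The rings are numbered so that ring A is a 2,4,6-trihydroxyphenyl with its ether oxygen on A-C1; ring B has the oxygen to A on B-C1 (between B-C2–H and B-C6–H), OH on B-C3 and B-C4 and the oxygen to C on B-C5; ring C has the oxygen to B on C-C1 (next to C-C2–H), the oxygen to D on the adjacent C-C6 and OH on C-C3, C-C4 and C-C5; ring D has the oxygen to C on D-C1 (between two C–H), OH on D-C3 and D-C5 and the oxygen to E on D-C4; ring E is a 3,4,5-trihydroxyphenyl bound through E-C1 (between two C–H). All rings are very electron-rich, so none offers an activating group for nucleophilic aromatic substitution, and three of the four ether oxygens (on A-C1, C-C6 and D-C4) are flanked by two ortho oxygen substituents, where copper-mediated couplings with aryl halides are weakest. Each ring has four or five oxygens, and for each one the synthesis must decide whether it stays a hydroxyl or becomes a bridge, and to which neighbour. Ring C is the hardest part: five contiguous oxygenated carbons, two of them neighbouring aryl ethers. The free polyphenol (pyrogallol- and hydroxyquinol-type rings) is oxidised by air, so all hydroxyls must stay masked to the last step, which must spare four diaryl ethers. The feature the plan uses is that B-C1 and D-C1 each lie between two C–H and two positions from an oxygenated carbon, and that in ring C the bond C-C1–C-C6 has C-C5–O on one side and C-C2–H on the other. A benzyne with its triple bond at C-C1≡C-C6 and a methoxy group on C-C5 takes up the ring B aryloxide at C-C1 and a second group at C-C6 in one operation.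

## Retrosynthesis

**35 ⇒ 34.** The thirteen O–H bonds are cut first, giving the tridecamethyl ether 34. Methyl is preferred to benzyl or silyl because every ring is commercial as a methyl ether and methyl ethers survive fluoride, organolithium, Grignard, copper and peracid steps. One Lewis-acid step should remove them all while leaving diaryl ethers intact. The forward step must reach all thirteen groups, and the product must be handled without air.

**34 ⇒ 32 + 14.** The C-C6–O–D-C1 bond is cut, with the oxygen kept on ring C. It is the most hindered and most central ether, so the cut divides the molecule into trimer phenol 32 and dimer 14. The cut is placed at D-C1 and not at C-C6 because D-C1 lies between two C–H and two positions from D-C3–OMe: it is the distal carbon of aryne 33, which fluoride releases from the ortho-silylaryl triflate 14. The forward reaction asks a hindered aryloxide to add to an unhindered, highly electrophilic carbon at room temperature.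

**32 ⇒ 29 ⇒ 26 + 5 (key).** In ring C both the C-C1–O bond to ring B and the C-C6–O bond are cut. Phenol 32 comes from iodide 29 by iodine–magnesium exchange, borylation and oxidation. Iodide 29 is the product of adding aryloxide 27 (from phenol 26) and an iodine atom across the triple bond of 3,4,5-trimethoxybenzyne 28, released from 5. Cutting only C-C1–O would leave C-C6–H to be oxidised beside two equally electron-rich rings, or would need a ring C halide that already carries a differentiated oxygen. The precursor is much simpler than the product: the methoxy group next to the triple bond of 28 fixes both new positions at once.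

**26 ⇒ 25 ⇒ 23 + 22.** The A-C1–O–B-C1 bond is cut with the oxygen on ring A (2,4,6-trimethoxyphenol 23). B-C1 again lies between two C–H, so ring B enters as aryne 24 from silyl triflate 22. A benzyl ether marks the one oxygen of ring B (on B-C5) that must act as the nucleophile in the key step; hydrogenolysis of 25 frees it as 26.

**22 ⇒ 19 ⇒ 17 ⇒ 16 ⇒ 15.** The silyl and triflate groups of 22 come from bromophenol 19 by the retro-Brook sequence (via 20 and 21). The hydroxyl of 19 comes from the formyl group of 17 by Dakin oxidation (via 18). Aldehyde 17 comes from commercial 3-hydroxy-4,5-dimethoxybenzaldehyde 15 by bromination next to the free hydroxyl (16) and O-benzylation. The formyl group is thus a masked phenol that ends as the leaving group of the aryne.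

**14 ⇒ 11 ⇒ 10 ⇒ 8 ⇒ 6 + 7.** Triflate 14 comes from bromophenol 11 (via 12 and 13), 11 from phenol 10, and 10 by Dakin oxidation of aldehyde 8 (via 9). In 8 the D-C4–O–E-C1 bond is cut with the oxygen on ring D. Syringaldehyde 6 supplies the hindered phenol and, as its formyl group, the future D-C1 oxygen. Ring E needs no second substituent beside its ether carbon and is commercial as (3,4,5-trimethoxyphenyl)boronic acid 7, so this one bond is made by an oxidative copper coupling at room temperature. There too the hindered oxygen is the nucleophile and the carbon it meets is unhindered. This gives 8 in one step from two commercial compounds, keeps the two-step precursor 5 for the ring that uses both carbons of the triple bond, and keeps the aldehyde of 6 out of an aryne reaction.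

**5 ⇒ 2 ⇒ 1.** Precursor 5, which provides ring C, is made from 3,4,5-trimethoxyphenol 1 by ortho-bromination (2) and the silylation, bromine–lithium exchange, silyl shift and triflation sequence (via 3 and 4).

## Roads not taken

**Alternative 1:** the most obvious plan cuts all four ethers as copper-mediated Ullmann couplings of methylated phenols with methylated bromoarenes, building the chain linearly. The hardest forward step would be the coupling of phenol 10 with the bromide A1, whose bromine sits between an aryloxy and a methoxy group. In three of the four bonds one partner carries two ortho oxygen substituents and both partners are electron-rich, so the copper-centred C–O bond formation with an aryl halide is slow and needs high temperature, where reduction of the halide competes. In the chosen plan the hindered oxygen is always the nucleophile and the carbon it meets is always unhindered: an aryne carbon for the three inner ethers, which needs no metal and no heat, and the commercial boronic acid 7 at room temperature for ring E. It also needs no halide at the final ether carbon of rings B, C and D.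

**Alternative 2:** B-C1, C-C1, D-C1 and E-C1 each have an oxygenated carbon para to them, so every ether could be cut as a fluoride displacement para to a formyl group, followed by Dakin oxidation of the formyl group to the para hydroxyl. Each electrophilic ring would be a 4-fluorobenzaldehyde with alkoxy groups on both sides of the formyl group; for ring C this is A2. The building blocks for rings B and C, such as A2, are not available and would each cost several steps. A formyl group flanked by two alkoxy donors is a weak activator, and in A2 the alkoxy group ortho to fluorine puts a donor on a carbon that carries negative charge in the addition intermediate. Only in ring D is the hydroxyl revealed by the Dakin step the next nucleophile; in rings B and C it would have to be capped again. The aryne needs no activating group and leaves hydrogen where the target has hydrogen.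

**Alternative 3:** ring B has its two ether carbons meta to each other with B-C6–H between them, the pattern given by a 1,3-benzdiyne equivalent. The 2-silyl-1,3-bis(triflate) A3 could in principle take up two aryloxides in one flask: addition, loss of the second triflate from the resulting carbanion, and a second addition. The two aryloxides (from 23 and from a ring C phenol) are different and both present when the first aryne forms, so they would compete and give mixed and doubled adducts. A3 is unsymmetrical, so which triflate leaves first is not controlled. The second aryne would have an alkoxy group on one side and an aryloxy group on the other, which gives no positional bias. Ring C would also have to enter as a nucleophile, which brings back the problem of differentiating its C-C6 oxygen.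

Key step: step 13

Remark: the target SMILES contains no stereocentre and no double-bond geometry, so no SMILES below carries a stereodescriptor; compounds 1, 6, 7, 15 and 23 are taken as commercial.

## Route

Step 1
Reactants: 1 3,4,5-trimethoxyphenol
Product: 2 2-bromo-3,4,5-trimethoxyphenol
Conditions: NBS (1.0 equiv), CH2Cl2, −78 °C to 0 °C
Reagents that add atoms: N-bromosuccinimide, O=C1CCC(=O)N1Br
Why: Electrophilic aromatic bromination ortho to the free hydroxyl; the two ortho positions are equivalent and the para position is blocked by OMe, so one equivalent at low temperature should give the monobromide.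

Step 2
Reactants: 2 2-bromo-3,4,5-trimethoxyphenol
Product: 5 3,4,5-trimethoxy-2-(trimethylsilyl)phenyl trifluoromethanesulfonate, via aryl trimethylsilyl ether 3 (not isolated), via lithium 2-silylphenolate 4 (not isolated)
Conditions: HMDS, THF, reflux, then evaporation; n-BuLi, THF, −78 °C; Tf2O, −78 °C to rt
Reagents that add atoms: hexamethyldisilazane, C[Si](C)(C)N[Si](C)(C)C; trifluoromethanesulfonic anhydride, O=S(=O)(OS(=O)(=O)C(F)(F)F)C(F)(F)F
Why: O-silylation, bromine–lithium exchange with 1,3-shift of silicon from oxygen to the lithiated carbon (retro-Brook rearrangement), then O-triflation of the phenolate; this is the standard one-flask route from an ortho-bromophenol to an ortho-silylaryl triflate.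

Step 3
Reactants: 6 syringaldehyde (4-hydroxy-3,5-dimethoxybenzaldehyde); 7 (3,4,5-trimethoxyphenyl)boronic acid
Product: 8 3,5-dimethoxy-4-(3,4,5-trimethoxyphenoxy)benzaldehyde
Conditions: Cu(OAc)2 (1 equiv), pyridine (5 equiv), 4 Å molecular sieves, CH2Cl2, air, rt; 7 (2 equiv)
Reagents that add atoms: none
Why: Chan–Lam–Evans oxidative O-arylation of a phenol with an arylboronic acid; the coupling tolerates phenols with two ortho substituents and an electron-withdrawing para group because the aryl partner is unhindered, air reoxidises the copper, and the formyl group is inert to copper diacetate at room temperature.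

Step 4
Reactants: 8 3,5-dimethoxy-4-(3,4,5-trimethoxyphenoxy)benzaldehyde
Product: 10 3,5-dimethoxy-4-(3,4,5-trimethoxyphenoxy)phenol, via aryl formate 9 (not isolated)
Conditions: mCPBA, CH2Cl2, 0 °C to rt; then K2CO3, MeOH, rt
Reagents that add atoms: 3-chloroperoxybenzoic acid, OOC(=O)c1cccc(Cl)c1
Why: Baeyer–Villiger (Dakin-type) oxidation: the electron-rich aryl group, with an aryloxy group para to the formyl group, migrates to oxygen, and methanolysis of formate 9 frees the hydroxyl on D-C1.

Step 5
Reactants: 10 3,5-dimethoxy-4-(3,4,5-trimethoxyphenoxy)phenol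
Product: 11 2-bromo-3,5-dimethoxy-4-(3,4,5-trimethoxyphenoxy)phenol
Conditions: NBS (1.0 equiv), CH2Cl2, −78 °C to 0 °C
Reagents that add atoms: N-bromosuccinimide, O=C1CCC(=O)N1Br
Why: Electrophilic bromination ortho to the free hydroxyl of ring D (D-C2 and D-C6 are equivalent); the free phenol ring should react before the fully etherified ring E.

Step 6
Reactants: 11 2-bromo-3,5-dimethoxy-4-(3,4,5-trimethoxyphenoxy)phenol
Product: 14 3,5-dimethoxy-4-(3,4,5-trimethoxyphenoxy)-2-(trimethylsilyl)phenyl trifluoromethanesulfonate, via aryl trimethylsilyl ether 12 (not isolated), via lithium 2-silylphenolate 13 (not isolated)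
Conditions: HMDS, THF, reflux, then evaporation; n-BuLi, THF, −78 °C; Tf2O, −78 °C to rt
Reagents that add atoms: hexamethyldisilazane, C[Si](C)(C)N[Si](C)(C)C; trifluoromethanesulfonic anhydride, O=S(=O)(OS(=O)(=O)C(F)(F)F)C(F)(F)F
Why: Same retro-Brook and triflation sequence as step 2; bromine–lithium exchange at −78 °C is faster than any deprotonation of the methoxylated rings.

Step 7
Reactants: 15 3-hydroxy-4,5-dimethoxybenzaldehyde
Product: 16 2-bromo-3-hydroxy-4,5-dimethoxybenzaldehyde
Conditions: Br2 (1.05 equiv), NaOAc, AcOH, rt
Reagents that add atoms: bromine, BrBr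
Why: Electrophilic bromination at the position ortho to the free hydroxyl and para to the C5 methoxy group, the site that 3-hydroxy-4-alkoxybenzaldehydes normally take bromine; bromination on the other side of the formyl group would, after the same steps, lead to the same product in step 11.

Step 8
Reactants: 16 2-bromo-3-hydroxy-4,5-dimethoxybenzaldehyde
Product: 17 3-(benzyloxy)-2-bromo-4,5-dimethoxybenzaldehyde
Conditions: BnBr, K2CO3, DMF, rt to 50 °C
Reagents that add atoms: benzyl bromide, BrCc1ccccc1
Why: Williamson ether synthesis; the benzyl group marks the oxygen that later becomes the nucleophilic B-C5–O.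

Step 9
Reactants: 17 3-(benzyloxy)-2-bromo-4,5-dimethoxybenzaldehyde
Product: 19 3-(benzyloxy)-2-bromo-4,5-dimethoxyphenol, via aryl formate 18 (not isolated)
Conditions: mCPBA, CH2Cl2, 0 °C to rt; then K2CO3, MeOH, rt
Reagents that add atoms: 3-chloroperoxybenzoic acid, OOC(=O)c1cccc(Cl)c1
Why: Baeyer–Villiger (Dakin-type) oxidation; the methoxy group para to the formyl group favours aryl migration, and methanolysis of formate 18 gives the phenol.

Step 10
Reactants: 19 3-(benzyloxy)-2-bromo-4,5-dimethoxyphenol
Product: 22 3-(benzyloxy)-4,5-dimethoxy-2-(trimethylsilyl)phenyl trifluoromethanesulfonate, via aryl trimethylsilyl ether 20 (not isolated), via lithium 2-silylphenolate 21 (not isolated)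
Conditions: HMDS, THF, reflux, then evaporation; n-BuLi, THF, −78 °C; Tf2O, −78 °C to rt
Reagents that add atoms: hexamethyldisilazane, C[Si](C)(C)N[Si](C)(C)C; trifluoromethanesulfonic anhydride, O=S(=O)(OS(=O)(=O)C(F)(F)F)C(F)(F)F
Why: Retro-Brook and triflation sequence as in step 2; the silyl shift to the adjacent lithiated carbon is intramolecular and should outrun attack on the benzyl ether.

Step 11
Reactants: 23 2,4,6-trimethoxyphenol; 22 3-(benzyloxy)-4,5-dimethoxy-2-(trimethylsilyl)phenyl trifluoromethanesulfonate
Product: 25 1-(benzyloxy)-2,3-dimethoxy-5-(2,4,6-trimethoxyphenoxy)benzene, via 3-(benzyloxy)-4,5-dimethoxybenzyne 24 (not isolated)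
Conditions: CsF (3 equiv), MeCN, rt
Reagents that add atoms: none
Why: Aryne O-arylation of a phenol: aryne 24 has its triple bond between B-C1 and B-C6 with the benzyloxy group on B-C5, so the doubly ortho-substituted aryloxide should add at B-C1, the carbon remote from that oxygen, and B-C6 is protonated.

Step 12
Reactants: 25 1-(benzyloxy)-2,3-dimethoxy-5-(2,4,6-trimethoxyphenoxy)benzene
Product: 26 2,3-dimethoxy-5-(2,4,6-trimethoxyphenoxy)phenol
Conditions: H2 (1 atm), 10% Pd/C, EtOAc–MeOH, rt
Reagents that add atoms: none
Why: Hydrogenolysis of the benzyl ether; methyl and diaryl ethers are inert, so only the B-C5 hydroxyl is freed.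

Step 13
Reactants: 26 2,3-dimethoxy-5-(2,4,6-trimethoxyphenoxy)phenol; 5 3,4,5-trimethoxy-2-(trimethylsilyl)phenyl trifluoromethanesulfonate
Product: 29 1-(2-iodo-3,4,5-trimethoxyphenoxy)-2,3-dimethoxy-5-(2,4,6-trimethoxyphenoxy)benzene, via potassium aryloxide 27 (not isolated), via 3,4,5-trimethoxybenzyne 28 (not isolated)
Conditions: KH (1.0 equiv), THF, 0 °C; then 5 (1.3 equiv), KF, 18-crown-6, n-C4F9I (3 equiv), THF, 0 °C to rt, dark
Reagents that add atoms: nonafluoro-1-iodobutane, FC(F)(F)C(F)(F)C(F)(F)C(F)(F)I
Why: Proposed new method: fluoride removes the silyl group of 5 and triflate leaves, giving 3,4,5-trimethoxybenzyne 28, whose triple bond (C-C1≡C-C6 of the future ring C) has C-C5–OMe on one side and C-C2–H on the other; the crown-ether-separated potassium aryloxide 27 should add to C-C1, the carbon remote from the methoxy group, because the aryne is distorted so that this carbon is the more linear and more electrophilic one and the negative charge developing at C-C6 lies in the ring plane next to the electron-withdrawing C-C5–O bond. With no O–H or N–H donor in the flask (27 is pre-formed with KH, the solvent is THF), the C-C6 carbanion, flanked by OMe and OAr, should be captured by iodine transfer from the excess perfluoroalkyl iodide; the perfluorobutyl anion then loses fluoride to give octafluorobutene, and that fluoride restarts aryne formation. The closest known reaction types are the two-component O-arylation of phenols by fluoride-generated arynes (same C–O bond, same meta selectivity with 3-alkoxyarynes) and the fluoride-triggered 1,2-difunctionalisation of arynes in which a heteroatom anion adds and the aryl anion is halogenated in situ by a polyhalogenated donor; what is new is this combination with a hindered aryloxide as the nucleophile. No ring is closed and no stereocentre is formed. Three selectivities are needed: addition at C-C1 and not C-C6 (secured by the methoxy group beside the triple bond), iodine capture faster than protonation or migration of the charge across the ether bridge to B-C6 (secured by the proton-free medium, the iodine donor present in excess from the start and the low temperature), and O- over C-arylation of the ambident phenoxide (secured by the potassium/18-crown-6 ion pair). In one operation ring C should receive both of its neighbouring substituents in defined positions, from a precursor that is two steps from a commercial phenol.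

Step 14
Reactants: 29 1-(2-iodo-3,4,5-trimethoxyphenoxy)-2,3-dimethoxy-5-(2,4,6-trimethoxyphenoxy)benzene
Product: 32 6-[2,3-dimethoxy-5-(2,4,6-trimethoxyphenoxy)phenoxy]-2,3,4-trimethoxyphenol, via arylmagnesium chloride 30 (not isolated), via dimethyl arylboronate 31 (not isolated)
Conditions: i-PrMgCl·LiCl, THF, −20 °C; B(OMe)3, −20 °C to rt; then 30% H2O2, aq NaOH, 0 °C
Reagents that add atoms: hydrogen peroxide, OO
Why: Iodine–magnesium exchange (assisted by the two ortho oxygen substituents), borylation of the Grignard reagent and oxidation of the arylboronate, an established way to turn an aryl iodide into a phenol; no other group in 29 reacts with these reagents.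

Step 15
Reactants: 32 6-[2,3-dimethoxy-5-(2,4,6-trimethoxyphenoxy)phenoxy]-2,3,4-trimethoxyphenol; 14 3,5-dimethoxy-4-(3,4,5-trimethoxyphenoxy)-2-(trimethylsilyl)phenyl trifluoromethanesulfonate
Product: 34 trideca-O-methyl ether of CNP0228612.0 (every hydroxyl of 35 as OMe), via 3,5-dimethoxy-4-(3,4,5-trimethoxyphenoxy)benzyne 33 (not isolated)
Conditions: CsF (4 equiv), MeCN–toluene, rt to 40 °C, 14 (1.5 equiv)
Reagents that add atoms: none
Why: Convergent aryne O-arylation: aryne 33 has its triple bond between D-C1 and D-C2 with D-C3–OMe beside it, so the hindered aryloxide of 32 should add at D-C1 and D-C2 is protonated, which forms the central, most hindered ether without a metal.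

Step 16
Reactants: 34 trideca-O-methyl ether of CNP0228612.0
Product: 35 CNP0228612.0 (tridecahydroxy pentaphenyl tetraether, rings A–E as defined above)
Conditions: BBr3 (excess), CH2Cl2, −78 °C to rt; MeOH then degassed water at 0 °C; isolation under argon
Reagents that add atoms: none
Why: Lewis-acid cleavage of aryl methyl ethers by BBr3 (bromide attacks the methyl group of the boron-complexed ether); diaryl ether bonds offer no such carbon and should remain, and work-up without air protects the pyrogallol- and hydroxyquinol-type rings.

## Compound list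

1 | 3,4,5-trimethoxyphenol | COc1cc(O)cc(OC)c1OC | starting material
2 | 2-bromo-3,4,5-trimethoxyphenol | COc1cc(O)c(Br)c(OC)c1OC | intermediate
3 | (2-bromo-3,4,5-trimethoxyphenoxy)trimethylsilane | COc1cc(O[Si](C)(C)C)c(Br)c(OC)c1OC | intermediate
4 | lithium 3,4,5-trimethoxy-2-(trimethylsilyl)phenolate | [Li+].COc1cc([O-])c([Si](C)(C)C)c(OC)c1OC | intermediate
5 | 3,4,5-trimethoxy-2-(trimethylsilyl)phenyl trifluoromethanesulfonate | COc1cc(OS(=O)(=O)C(F)(F)F)c([Si](C)(C)C)c(OC)c1OC | intermediate
6 | syringaldehyde (4-hydroxy-3,5-dimethoxybenzaldehyde) | COc1cc(C=O)cc(OC)c1O | starting material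
7 | (3,4,5-trimethoxyphenyl)boronic acid | COc1cc(B(O)O)cc(OC)c1OC | starting material
8 | 3,5-dimethoxy-4-(3,4,5-trimethoxyphenoxy)benzaldehyde | COc1cc(C=O)cc(OC)c1Oc1cc(OC)c(OC)c(OC)c1 | intermediate
9 | 3,5-dimethoxy-4-(3,4,5-trimethoxyphenoxy)phenyl formate | COc1cc(OC=O)cc(OC)c1Oc1cc(OC)c(OC)c(OC)c1 | intermediate
10 | 3,5-dimethoxy-4-(3,4,5-trimethoxyphenoxy)phenol | COc1cc(O)cc(OC)c1Oc1cc(OC)c(OC)c(OC)c1 | intermediate
11 | 2-bromo-3,5-dimethoxy-4-(3,4,5-trimethoxyphenoxy)phenol | COc1cc(O)c(Br)c(OC)c1Oc1cc(OC)c(OC)c(OC)c1 | intermediate
12 | [2-bromo-3,5-dimethoxy-4-(3,4,5-trimethoxyphenoxy)phenoxy]trimethylsilane | COc1cc(O[Si](C)(C)C)c(Br)c(OC)c1Oc1cc(OC)c(OC)c(OC)c1 | intermediate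
13 | lithium 3,5-dimethoxy-4-(3,4,5-trimethoxyphenoxy)-2-(trimethylsilyl)phenolate | [Li+].COc1cc([O-])c([Si](C)(C)C)c(OC)c1Oc1cc(OC)c(OC)c(OC)c1 | intermediate
14 | 3,5-dimethoxy-4-(3,4,5-trimethoxyphenoxy)-2-(trimethylsilyl)phenyl trifluoromethanesulfonate | COc1cc(OS(=O)(=O)C(F)(F)F)c([Si](C)(C)C)c(OC)c1Oc1cc(OC)c(OC)c(OC)c1 | intermediate
15 | 3-hydroxy-4,5-dimethoxybenzaldehyde | COc1cc(C=O)cc(O)c1OC | starting material
16 | 2-bromo-3-hydroxy-4,5-dimethoxybenzaldehyde | COc1cc(C=O)c(Br)c(O)c1OC | intermediate
17 | 3-(benzyloxy)-2-bromo-4,5-dimethoxybenzaldehyde | COc1cc(C=O)c(Br)c(OCc2ccccc2)c1OC | intermediate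
18 | 3-(benzyloxy)-2-bromo-4,5-dimethoxyphenyl formate | COc1cc(OC=O)c(Br)c(OCc2ccccc2)c1OC | intermediate
19 | 3-(benzyloxy)-2-bromo-4,5-dimethoxyphenol | COc1cc(O)c(Br)c(OCc2ccccc2)c1OC | intermediate
20 | [3-(benzyloxy)-2-bromo-4,5-dimethoxyphenoxy]trimethylsilane | COc1cc(O[Si](C)(C)C)c(Br)c(OCc2ccccc2)c1OC | intermediate
21 | lithium 3-(benzyloxy)-4,5-dimethoxy-2-(trimethylsilyl)phenolate | [Li+].COc1cc([O-])c([Si](C)(C)C)c(OCc2ccccc2)c1OC | intermediate
22 | 3-(benzyloxy)-4,5-dimethoxy-2-(trimethylsilyl)phenyl trifluoromethanesulfonate | COc1cc(OS(=O)(=O)C(F)(F)F)c([Si](C)(C)C)c(OCc2ccccc2)c1OC | intermediate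
23 | 2,4,6-trimethoxyphenol | COc1cc(OC)c(O)c(OC)c1 | starting material
24 | 3-(benzyloxy)-4,5-dimethoxybenzyne (1,2-didehydro) | COC1=CC#CC(OCc2ccccc2)=C1OC | intermediate
25 | 1-(benzyloxy)-2,3-dimethoxy-5-(2,4,6-trimethoxyphenoxy)benzene | COc1cc(OC)c(Oc2cc(OC)c(OC)c(OCc3ccccc3)c2)c(OC)c1 | intermediate
26 | 2,3-dimethoxy-5-(2,4,6-trimethoxyphenoxy)phenol | COc1cc(OC)c(Oc2cc(O)c(OC)c(OC)c2)c(OC)c1 | intermediate
27 | potassium 2,3-dimethoxy-5-(2,4,6-trimethoxyphenoxy)phenolate | [K+].COc1cc(OC)c(Oc2cc([O-])c(OC)c(OC)c2)c(OC)c1 | intermediate
28 | 3,4,5-trimethoxybenzyne (1,2-didehydro-3,4,5-trimethoxybenzene) | COC1=C(OC)C(OC)=CC#C1 | intermediate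
29 | 1-(2-iodo-3,4,5-trimethoxyphenoxy)-2,3-dimethoxy-5-(2,4,6-trimethoxyphenoxy)benzene | COc1cc(OC)c(Oc2cc(OC)c(OC)c(Oc3cc(OC)c(OC)c(OC)c3I)c2)c(OC)c1 | intermediate
30 | {6-[2,3-dimethoxy-5-(2,4,6-trimethoxyphenoxy)phenoxy]-2,3,4-trimethoxyphenyl}magnesium chloride | COc1cc(OC)c(Oc2cc(OC)c(OC)c(Oc3cc(OC)c(OC)c(OC)c3[Mg]Cl)c2)c(OC)c1 | intermediate
31 | dimethyl {6-[2,3-dimethoxy-5-(2,4,6-trimethoxyphenoxy)phenoxy]-2,3,4-trimethoxyphenyl}boronate | COc1cc(OC)c(Oc2cc(OC)c(OC)c(Oc3cc(OC)c(OC)c(OC)c3B(OC)OC)c2)c(OC)c1 | intermediate
32 | 6-[2,3-dimethoxy-5-(2,4,6-trimethoxyphenoxy)phenoxy]-2,3,4-trimethoxyphenol | COc1cc(OC)c(Oc2cc(OC)c(OC)c(Oc3cc(OC)c(OC)c(OC)c3O)c2)c(OC)c1 | intermediate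
33 | 3,5-dimethoxy-4-(3,4,5-trimethoxyphenoxy)benzyne (1,2-didehydro) | COC1=CC#CC(OC)=C1Oc1cc(OC)c(OC)c(OC)c1 | intermediate
34 | trideca-O-methyl ether of CNP0228612.0 | COc1cc(OC)c(Oc2cc(OC)c(OC)c(Oc3cc(OC)c(OC)c(OC)c3Oc3cc(OC)c(Oc4cc(OC)c(OC)c(OC)c4)c(OC)c3)c2)c(OC)c1 | intermediate
35 | CNP0228612.0 | Oc1cc(O)c(Oc2cc(O)c(O)c(Oc3cc(O)c(O)c(O)c3Oc3cc(O)c(Oc4cc(O)c(O)c(O)c4)c(O)c3)c2)c(O)c1 | target

## Step count and risk

Total: 16 steps. Longest linear sequence: 10 steps (15 → 16 → 17 → 19 → 22 → 25 → 26 → 29 → 32 → 34 → 35).

**Step 13 (key step, proposed new method).** The most likely failure is protonation of the C-C6 carbanion (by traces of water, the crown ether or THF) faster than iodine transfer, which would give the iodine-free ether. Other risks are migration of the negative charge across the ether oxygen to B-C6 before capture, and electron transfer from the electron-rich aryloxide to the perfluoroalkyl iodide. The fallback uses known chemistry and sets out from 26. Copper-catalysed Ullmann coupling (CuI, N,N-dimethylglycine, Cs2CO3, dioxane, 90 °C) with 6-bromo-2,3,4-trimethoxybenzaldehyde F1 (one formylation step from a commercial bromoarene), whose bromine is activated by the ortho formyl group and has only one ortho substituent, should give 6-[2,3-dimethoxy-5-(2,4,6-trimethoxyphenoxy)phenoxy]-2,3,4-trimethoxybenzaldehyde F2. Dakin oxidation (mCPBA, then K2CO3 in MeOH) through the aryl formate F3 should then give phenol 32, where the route is rejoined without passing through 29.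

**Step 15.** The hindered aryloxide of 32 may add too slowly, so that aryne 33 is consumed by fluoride, solvent or its own precursor. The fallback abandons the convergent aryne union and sets out from 32. Displacement of fluoride from commercial 4-fluoro-2,6-dimethoxybenzaldehyde (K2CO3, DMF, 120 °C), whose reacting carbon is unhindered, should give the tetramer aldehyde F4. Dakin oxidation through formate F5 should give the tetramer phenol F6. Chan–Lam coupling of F6 with boronic acid 7 (Cu(OAc)2, pyridine, 4 Å molecular sieves, CH2Cl2, air, rt), as in step 3, should then give 34.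

**Step 16.** Thirteen ether cleavages must all go to completion, and the free polyphenol may be oxidised during isolation. The fallback changes how the product is isolated. From 34, the crude demethylation mixture is acetylated at once (Ac2O, pyridine) to the tridecaacetate F7, which is stable and can be purified on silica. Zemplén deacetylation (catalytic NaOMe, degassed MeOH, then acidic resin) should release 35 under argon.

**Step 5.** Bromine may also enter ring E, or a second bromine may enter ring D. The fallback replaces electrophilic substitution by directed metalation and sets out from 10. Isopropyl isocyanate should give the N-isopropylcarbamate F8. In-situ N-silylation (TMSOTf, TMEDA), ortho-lithiation (n-BuLi, TMEDA, −78 °C) between the carbamate and D-C3–OMe, and TMSCl should give the ortho-silyl carbamate F9. Carbamate cleavage and triflation in one flask (DBU, Et2NH, MeCN; then PhNTf2) should give 14, bypassing 11.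

**Step 11.** The very electron-rich aryloxide of 23 may be arylated on carbon, or the aryne may be lost to side reactions before the hindered oxygen adds. The fallback sets out from 23. Ullmann coupling (CuI, N,N-dimethylglycine, Cs2CO3, dioxane, 100 °C) with commercial 5-bromo-2,3-dimethoxybenzaldehyde should give 2,3-dimethoxy-5-(2,4,6-trimethoxyphenoxy)benzaldehyde F10. Dakin oxidation through formate F11 should give 26, which replaces steps 7 to 12 at the cost of a copper coupling of a hindered phenol.

## Further compounds

F1 | step 13 | 6-bromo-2,3,4-trimethoxybenzaldehyde | COc1cc(Br)c(C=O)c(OC)c1OC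
F2 | step 13 | 6-[2,3-dimethoxy-5-(2,4,6-trimethoxyphenoxy)phenoxy]-2,3,4-trimethoxybenzaldehyde | COc1cc(OC)c(Oc2cc(OC)c(OC)c(Oc3cc(OC)c(OC)c(OC)c3C=O)c2)c(OC)c1
F3 | step 13 | 6-[2,3-dimethoxy-5-(2,4,6-trimethoxyphenoxy)phenoxy]-2,3,4-trimethoxyphenyl formate | COc1cc(OC)c(Oc2cc(OC)c(OC)c(Oc3cc(OC)c(OC)c(OC)c3OC=O)c2)c(OC)c1
F4 | step 15 | 4-{6-[2,3-dimethoxy-5-(2,4,6-trimethoxyphenoxy)phenoxy]-2,3,4-trimethoxyphenoxy}-2,6-dimethoxybenzaldehyde | COc1cc(OC)c(Oc2cc(OC)c(OC)c(Oc3cc(OC)c(OC)c(OC)c3Oc3cc(OC)c(C=O)c(OC)c3)c2)c(OC)c1
F5 | step 15 | 4-{6-[2,3-dimethoxy-5-(2,4,6-trimethoxyphenoxy)phenoxy]-2,3,4-trimethoxyphenoxy}-2,6-dimethoxyphenyl formate | COc1cc(OC)c(Oc2cc(OC)c(OC)c(Oc3cc(OC)c(OC)c(OC)c3Oc3cc(OC)c(OC=O)c(OC)c3)c2)c(OC)c1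
F6 | step 15 | 4-{6-[2,3-dimethoxy-5-(2,4,6-trimethoxyphenoxy)phenoxy]-2,3,4-trimethoxyphenoxy}-2,6-dimethoxyphenol | COc1cc(OC)c(Oc2cc(OC)c(OC)c(Oc3cc(OC)c(OC)c(OC)c3Oc3cc(OC)c(O)c(OC)c3)c2)c(OC)c1
F7 | step 16 | trideca-O-acetate of CNP0228612.0 | CC(=O)Oc1cc(OC(C)=O)c(Oc2cc(OC(C)=O)c(OC(C)=O)c(Oc3cc(OC(C)=O)c(OC(C)=O)c(OC(C)=O)c3Oc3cc(OC(C)=O)c(Oc4cc(OC(C)=O)c(OC(C)=O)c(OC(C)=O)c4)c(OC(C)=O)c3)c2)c(OC(C)=O)c1
F8 | step 5 | 3,5-dimethoxy-4-(3,4,5-trimethoxyphenoxy)phenyl N-isopropylcarbamate | COc1cc(OC(=O)NC(C)C)cc(OC)c1Oc1cc(OC)c(OC)c(OC)c1
F9 | step 5 | 3,5-dimethoxy-4-(3,4,5-trimethoxyphenoxy)-2-(trimethylsilyl)phenyl N-isopropylcarbamate | COc1cc(OC(=O)NC(C)C)c([Si](C)(C)C)c(OC)c1Oc1cc(OC)c(OC)c(OC)c1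
F10 | step 11 | 2,3-dimethoxy-5-(2,4,6-trimethoxyphenoxy)benzaldehyde | COc1cc(OC)c(Oc2cc(C=O)c(OC)c(OC)c2)c(OC)c1
F11 | step 11 | 2,3-dimethoxy-5-(2,4,6-trimethoxyphenoxy)phenyl formate | COc1cc(OC)c(Oc2cc(OC=O)c(OC)c(OC)c2)c(OC)c1
A1 | alternative 1 | 1-(2-bromo-3,4,5-trimethoxyphenoxy)-2,3-dimethoxy-5-(2,4,6-trimethoxyphenoxy)benzene | COc1cc(OC)c(Oc2cc(OC)c(OC)c(Oc3cc(OC)c(OC)c(OC)c3Br)c2)c(OC)c1
A2 | alternative 2 | 3-(benzyloxy)-4-fluoro-2,6-dimethoxybenzaldehyde | COc1cc(F)c(OCc2ccccc2)c(OC)c1C=O
A3 | alternative 3 | 4,5-dimethoxy-2-(trimethylsilyl)-1,3-phenylene bis(trifluoromethanesulfonate) | COc1cc(OS(=O)(=O)C(F)(F)F)c([Si](C)(C)C)c(OS(=O)(=O)C(F)(F)F)c1OC
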